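## Retrosynthetic overview

1. The target, a 6,8'-linked bis-coumarin, comes from its 4,4'-dihydroxy precursor by double O-methylation. Both pyranone rings are closed last and together, by a two-fold diethyl carbonate annulation of a biaryl bis(ortho-hydroxyacetophenone).
2. That bis-ketone comes from a biaryl mono-ketone phenol by Friedel–Crafts acetylation and ortho-demethylation on ring A (the ring that becomes the 6-linked coumarin).
3. Key disconnection: the biaryl bond. Both carbons are innately nucleophilic (ortho or para to oxygen). Ring A is reversed in polarity as an aryllead triacetate (aryl cation equivalent) and delivered to the only free ortho carbon of a ring B phenoxide that already carries its acetyl group. Regiochemistry and the axis are fixed in this one step.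
4. Both partners come from 3,5-dimethoxytoluene. Ring order: the two benzene rings are bought, the axis is made in step 3, the two lactone rings in step 5.

Assumption: the SMILES has no descriptor for the biaryl axis, which is the only stereo-element. I take the target as the M atropisomer, which I recall as the hand reported for natural desertorin C. A SMILES string cannot show the sense of the axis, so it is given as M or P in each name.

## Route

Step 1
Reactants: 1 3,5-dimethoxytoluene (1,3-dimethoxy-5-methylbenzene)
Product: 3 1-(2-hydroxy-4-methoxy-6-methylphenyl)ethan-1-one, via 2,4-dimethoxy-6-methylacetophenone 2 (not isolated)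
Conditions: AcCl (1.1 equiv), AlCl3 (2.5 equiv), CH2Cl2, 0 °C to 40 °C; aqueous work-up
Reagents that add atoms: acetyl chloride CC(=O)Cl
Why: Friedel–Crafts acylation goes to the position ortho to methyl and para to a methoxy group, and the aluminium chelate of the resulting ortho-methoxy ketone then cleaves only the flanking methyl ether (chelation-directed demethylation), leaving the para methoxy group intact.

Step 2
Reactants: 1 3,5-dimethoxytoluene
Product: 4 (2,4-dimethoxy-6-methylphenyl)lead triacetate
Conditions: Pb(OAc)4 (1.0 equiv), Hg(OAc)2 (5 mol %), CHCl3/AcOH, 40 °C, dark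
Reagents that add atoms: lead tetraacetate CC(=O)O[Pb](OC(C)=O)(OC(C)=O)OC(C)=O
Why: Electrophilic aromatic metalation (mercuration then mercury-to-lead exchange, direct plumbation) takes place at the same most nucleophilic carbon as in step 1 and stores ring A on tetravalent lead as an aryl cation equivalent.

Step 3
Reactants: 3 1-(2-hydroxy-4-methoxy-6-methylphenyl)ethan-1-one; 4 (2,4-dimethoxy-6-methylphenyl)lead triacetate
Product: 7 (P)-1-(2-hydroxy-2',4',6-trimethoxy-4,6'-dimethyl-[1,1'-biphenyl]-3-yl)ethan-1-one, via lithium phenoxide 5 (not isolated), via aryl(aryloxy)lead diacetate 6 (not isolated)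
Conditions: n-BuLi (1.0 equiv), toluene, −78 to 0 °C; brucine (3 equiv), 4 Å MS, then 4 (1.2 equiv), −20 °C to rt; recrystallise
Reagents that add atoms: none
Why: Proposed new method: the aryl group on tetravalent lead is an aryl cation equivalent, so the normally nucleophilic ring A carbon is delivered as an electrophile by ligand coupling within the brucine-coordinated species 6 to the only free ortho carbon of the phenoxide (between O and OMe), and loss of the ortho proton restores the phenol (Pinhey ortho-arylation of phenols; closest known type is the brucine-mediated asymmetric coupling of lithium phenoxides with aryllead triacetates to hindered biaryls), the chiral amine on lead fixing the sense of twist of the four-fold ortho-substituted axis as the C–C bond forms, with recrystallisation to bring 7 to a single atropisomer.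

Step 4
Reactants: 7 (P)-1-(2-hydroxy-2',4',6-trimethoxy-4,6'-dimethyl-[1,1'-biphenyl]-3-yl)ethan-1-one
Product: 9 (P)-1,1'-(2,4'-dihydroxy-2',6-dimethoxy-4,6'-dimethyl-[1,1'-biphenyl]-3,5'-diyl)di(ethan-1-one), via trimethoxy diketone 8 (not isolated)
Conditions: AlCl3 (4 equiv), then AcCl (1.3 equiv), CH2Cl2, 0 °C to rt; aqueous work-up
Reagents that add atoms: acetyl chloride CC(=O)Cl
Why: Friedel–Crafts acylation occurs on the electron-rich ring A at the carbon ortho to methyl and para to methoxy (ring B is deactivated by its aluminium-chelated ketone), and the new ketone's aluminium chelate cleaves only the methyl ether ortho to it (chelation-directed demethylation), with no bond at the axis touched so the P configuration is kept.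

Step 5
Reactants: 9 (P)-1,1'-(2,4'-dihydroxy-2',6-dimethoxy-4,6'-dimethyl-[1,1'-biphenyl]-3,5'-diyl)di(ethan-1-one)
Product: 10 (M)-4,4'-dihydroxy-7,7'-dimethoxy-5,5'-dimethyl-2H,2'H-[6,8'-bichromene]-2,2'-dione
Conditions: NaH (8 equiv), (EtO)2CO (10 equiv), toluene, 90 °C; then aq. HCl
Reagents that add atoms: diethyl carbonate CCOC(=O)OCC
Why: Two-fold Claisen-type acylation of the methyl ketone enolates by diethyl carbonate and lactonisation onto the neighbouring phenoxides gives both 4-hydroxycoumarin rings at once; the axis is untouched and the descriptor changes from P to M only because the ring B phenol oxygen becomes the higher-ranked lactone oxygen.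

Step 6
Reactants: 10 (M)-4,4'-dihydroxy-7,7'-dimethoxy-5,5'-dimethyl-2H,2'H-[6,8'-bichromene]-2,2'-dione
Product: 11 (M)-4,4',7,7'-tetramethoxy-5,5'-dimethyl-2H,2'H-[6,8'-bichromene]-2,2'-dione (desertorin C, CNP0271624.0)
Conditions: Me2SO4 (3 equiv), K2CO3 (4 equiv), acetone, reflux
Reagents that add atoms: dimethyl sulfate COS(=O)(=O)OC
Why: O-Alkylation of the two vinylogous acids (4-hydroxycoumarins) with a hard methylating agent gives the 4-methoxycoumarins in preference to C3-methylation, and the axis is not affected.

## Compound list

1 | 3,5-dimethoxytoluene | Cc1cc(OC)cc(OC)c1 | starting material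
2 | 1-(2,4-dimethoxy-6-methylphenyl)ethan-1-one | CC(=O)c1c(C)cc(OC)cc1OC | intermediate
3 | 1-(2-hydroxy-4-methoxy-6-methylphenyl)ethan-1-one | CC(=O)c1c(C)cc(OC)cc1O | intermediate
4 | (2,4-dimethoxy-6-methylphenyl)lead triacetate | CC(=O)O[Pb](OC(C)=O)(OC(C)=O)c1c(C)cc(OC)cc1OC | intermediate
5 | lithium 2-acetyl-5-methoxy-3-methylphenolate | [Li+].[O-]c1cc(OC)cc(C)c1C(C)=O | intermediate
6 | (2-acetyl-5-methoxy-3-methylphenoxy)(2,4-dimethoxy-6-methylphenyl)lead diacetate | CC(=O)O[Pb](OC(C)=O)(Oc1cc(OC)cc(C)c1C(C)=O)c1c(C)cc(OC)cc1OC | intermediate
7 | (P)-1-(2-hydroxy-2',4',6-trimethoxy-4,6'-dimethyl-[1,1'-biphenyl]-3-yl)ethan-1-one; seen along the axis, the quarter turn from the ring A ortho-methoxy carbon to the ring B ortho-methoxy carbon is clockwise | CC(=O)c1c(C)cc(OC)c(-c2c(C)cc(OC)cc2OC)c1O | intermediate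
8 | (P)-1,1'-(2-hydroxy-2',4',6-trimethoxy-4,6'-dimethyl-[1,1'-biphenyl]-3,5'-diyl)di(ethan-1-one) | CC(=O)c1c(C)cc(OC)c(-c2c(C)c(C(C)=O)c(OC)cc2OC)c1O | intermediate
9 | (P)-1,1'-(2,4'-dihydroxy-2',6-dimethoxy-4,6'-dimethyl-[1,1'-biphenyl]-3,5'-diyl)di(ethan-1-one) | CC(=O)c1c(C)cc(OC)c(-c2c(C)c(C(C)=O)c(O)cc2OC)c1O | intermediate
10 | (M)-4,4'-dihydroxy-7,7'-dimethoxy-5,5'-dimethyl-2H,2'H-[6,8'-bichromene]-2,2'-dione | COc1cc2oc(=O)cc(O)c2c(C)c1-c1c(OC)cc(C)c2c(O)cc(=O)oc12 | intermediate
11 | (M)-4,4',7,7'-tetramethoxy-5,5'-dimethyl-2H,2'H-[6,8'-bichromene]-2,2'-dione; seen along the axis, the quarter turn from C7 (OMe) of the 6-linked unit to C8a' (lactone oxygen side) of the 8'-linked unit is counter-clockwise | COc1cc2oc(=O)cc(OC)c2c(C)c1-c1c(OC)cc(C)c2c(OC)cc(=O)oc12 | target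

## Step count and risks

Total step count: 6. Longest linear sequence: 5 steps (steps 1, 3, 4, 5, 6 from compound 1); step 2 is a one-step branch.

Most likely to fail, first: step 3. The phenoxide is chelated and acyl-deactivated, ligand coupling could go to the acyl-bearing ortho carbon instead, and the sense and level of induction by natural brucine (one hand only) cannot be predicted. The axis of 7 must be confirmed by ECD, and P is required. The fallback keeps 4 as the aryl cation equivalent but changes the nucleophile to a cyclic 1,3-dione and makes ring B aromatic afterwards. It sets out from compound 4. Pinhey C-arylation of 5-methylcyclohexane-1,3-dione F1 (pyridine, CHCl3, 40 °C) gives 2-(2,4-dimethoxy-6-methylphenyl)-5-methylcyclohexane-1,3-dione F2. Iodine in methanol at reflux (enol ether formation and dehydrogenation) aromatises F2 to the racemic resorcinol monomethyl ether. Its atropisomers are separated on a chiral stationary phase to give (P)-2',4',6-trimethoxy-4,6'-dimethyl-[1,1'-biphenyl]-2-ol F3. AcCl/AlCl3 then acetylates both rings: ring B by O-acetylation and Fries shift to its only free ortho position, ring A as in step 4 with loss of the flanking O-methyl group. The fallback comes back to the route at compound 9.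

Second: step 4. Risks are acylation at the wrong ring A carbon, para-Fries chemistry on ring B, over-demethylation, and acid-induced erosion of the axis. The fallback installs the ring A acetyl group before the biaryl bond is made. It sets out from compound 2, isolated by running step 1 at 0 °C and quenching before demethylation. Plumbation with Pb(OAc)4 and catalytic Hg(OAc)2 gives (5-acetyl-2,4-dimethoxy-6-methylphenyl)lead triacetate F4. F4 is coupled with lithium phenoxide 5 under the brucine conditions of step 3. The fallback comes back to the route at compound 8, now isolated, which BCl3 (CH2Cl2, −78 to 0 °C) demethylates only ortho to the ring A ketone to give 9.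

Third: step 2. Direct plumbation may give the isomer between the two methoxy groups, benzylic acetoxylation or oxidative homocoupling. The fallback fixes the position by halogenation and makes the carbon–lead bond by transmetallation. It sets out from compound 1. NBS in MeCN at 0 °C gives 2-bromo-1,5-dimethoxy-3-methylbenzene F5. Bromine–lithium exchange (n-BuLi, THF, −78 °C), B(Oi-Pr)3 and aqueous acid give (2,4-dimethoxy-6-methylphenyl)boronic acid F6. Boron-to-lead exchange with Pb(OAc)4 and catalytic Hg(OAc)2 in CHCl3 comes back to the route at compound 4.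

## Further compounds

F1 | step 3 | 5-methylcyclohexane-1,3-dione | CC1CC(=O)CC(=O)C1
F2 | step 3 | 2-(2,4-dimethoxy-6-methylphenyl)-5-methylcyclohexane-1,3-dione (tautomer and diastereomer mixture, all stereo lost on aromatisation) | CC1CC(=O)C(c2c(C)cc(OC)cc2OC)C(=O)C1
F3 | step 3 | (P)-2',4',6-trimethoxy-4,6'-dimethyl-[1,1'-biphenyl]-2-ol | Cc1cc(O)c(-c2c(C)cc(OC)cc2OC)c(OC)c1
F4 | step 4 | (5-acetyl-2,4-dimethoxy-6-methylphenyl)lead triacetate | CC(=O)O[Pb](OC(C)=O)(OC(C)=O)c1c(C)c(C(C)=O)c(OC)cc1OC
F5 | step 2 | 2-bromo-1,5-dimethoxy-3-methylbenzene | Cc1cc(OC)cc(OC)c1Br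
F6 | step 2 | (2,4-dimethoxy-6-methylphenyl)boronic acid | Cc1cc(OC)cc(OC)c1B(O)O
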